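**Plan**

- Chain numbering: C1 (CH2 on furan ring A), C2 (CH–OAc), C3=C4(Me), C5H2, C6=C7, C8(Me)=C9, C10H2, C11H2 (on furan ring B). No ring is built; both furans are bought.
- Enabling feature: C3=C4(Me)–C5H2–C6=C7 is a 1,4-diene whose C7 adjoins C8=C9. The retrosynthesis cuts C4–C5 and returns the C3 hydrogen to C7, giving an alkyne (C1–C4) and a skipped diene (C5–C11).
- The alkyne is cut at C2–C3 (alkynyl Grignard on a furylacetic Weinreb amide). The diene is cut at C8=C9 (Wittig) and C6–C7 (copper-catalysed vinyl–allyl coupling).
- Forward: four steps to the (S)-propargylic acetate, five steps to the E-1,4-diene, then the ruthenium coupling joins C4–C5 last and gives the target directly.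
- Stereochemistry: C2 (S) from Noyori transfer hydrogenation of the ynone with the (S,S)-TsDPEN ruthenium catalyst. 8E comes from the stabilised Wittig; 3E and 6E come from the syn addition and the β-hydride elimination of the ruthenium step.

Key step: step 10

Remark: both furyl carboxylic acids, the two Grignard solutions and the phosphorane are taken as purchasable; in the SMILES of 18 and F5 the cyclopentadienyl ligands are drawn with a single bond to the metal, and acetonitrile and PF6 are left out of 18.

**Route**

Step 1
Reactants: 1 2-(furan-3-yl)acetic acid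
Product: 3 2-(furan-3-yl)-N-methoxy-N-methylacetamide, via acyl imidazolide 2 (not isolated)
Conditions: CDI, CH2Cl2, rt; then MeNHOMe·HCl, rt
Reagents that add atoms: N,O-dimethylhydroxylamine hydrochloride, CNOC.Cl; 1,1'-carbonyldiimidazole, O=C(n1ccnc1)n1ccnc1 (its imidazole is carried by 2 only)
Why: Weinreb amide formation by CDI activation of the acid as acyl imidazolide 2 and aminolysis, under neutral conditions that leave the furan alone.

Step 2
Reactants: 3 2-(furan-3-yl)-N-methoxy-N-methylacetamide; 4 prop-1-ynylmagnesium bromide
Product: 6 1-(furan-3-yl)pent-3-yn-2-one, via magnesium hemiaminal chelate 5 (not isolated)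
Conditions: MeC≡CMgBr (1.3 equiv), THF, −78 to 0 °C; cold aq. NH4Cl
Reagents that add atoms: none
Why: Weinreb ketone synthesis, in which chelate 5 survives until the quench so that only one alkynyl group is delivered, while the weakly basic alkynyl Grignard should not enolise the furylacetyl CH2.

Step 3
Reactants: 6 1-(furan-3-yl)pent-3-yn-2-one
Product: 7 (2S)-1-(furan-3-yl)pent-3-yn-2-ol
Conditions: Ru[(S,S)-TsDPEN](p-cymene) (2 mol %), i-PrOH, rt
Reagents that add atoms: none
Why: Noyori asymmetric transfer hydrogenation of an α,β-acetylenic ketone, in which the propynyl group takes the place an aryl group has in acetophenone-type substrates in the six-membered hydride/proton transfer transition state, so the (S,S)-catalyst should give the (S)-carbinol, and the base-free medium spares the acidic furylmethylene group.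

Step 4
Reactants: 7 (2S)-1-(furan-3-yl)pent-3-yn-2-ol
Product: 8 (2S)-1-(furan-3-yl)pent-3-yn-2-yl acetate
Conditions: Ac2O, pyridine, DMAP (cat.), CH2Cl2, 0 °C to rt
Reagents that add atoms: acetic anhydride, CC(=O)OC(C)=O
Why: DMAP-catalysed O-acylation that does not touch the C2–O bond, so the configuration is retained.

Step 5
Reactants: 9 3-(furan-3-yl)propanoic acid
Product: 10 3-(furan-3-yl)propan-1-ol
Conditions: LiAlH4, THF, 0 °C to rt; aqueous work-up
Reagents that add atoms: none
Why: hydride reduction of a carboxylic acid to the primary alcohol, to which the furan is inert.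

Step 6
Reactants: 10 3-(furan-3-yl)propan-1-ol; 11 ethyl 2-(triphenylphosphoranylidene)propanoate
Product: 13 ethyl (2E)-5-(furan-3-yl)-2-methylpent-2-enoate, via 3-(furan-3-yl)propanal 12 (not isolated)
Conditions: Dess–Martin periodinane, CH2Cl2, 0 °C to rt; then 11 (1.5 equiv), rt
Reagents that add atoms: none
Why: Dess–Martin oxidation followed in the same flask by Wittig olefination of aldehyde 12, where the α-methyl-stabilised ylide should give the E-trisubstituted enoate that becomes the 8E alkene.

Step 7
Reactants: 13 ethyl (2E)-5-(furan-3-yl)-2-methylpent-2-enoate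
Product: 14 (2E)-5-(furan-3-yl)-2-methylpent-2-en-1-ol
Conditions: i-Bu2AlH (2.2 equiv), CH2Cl2, −78 °C; aq. potassium sodium tartrate
Reagents that add atoms: none
Why: 1,2-reduction of an α,β-unsaturated ester by i-Bu2AlH, without conjugate reduction or change of alkene geometry.

Step 8
Reactants: 14 (2E)-5-(furan-3-yl)-2-methylpent-2-en-1-ol
Product: 15 3-[(3E)-5-bromo-4-methylpent-3-en-1-yl]furan
Conditions: CBr4, PPh3, CH2Cl2, 0 °C
Reagents that add atoms: tetrabromomethane, BrC(Br)(Br)Br
Why: Appel reaction, in which bromide displaces the alkoxyphosphonium group at the primary allylic carbon under neutral conditions that should neither transpose the alkene nor harm the furan.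

Step 9
Reactants: 15 3-[(3E)-5-bromo-4-methylpent-3-en-1-yl]furan; 16 vinylmagnesium bromide
Product: 17 3-[(3E)-4-methylhepta-3,6-dien-1-yl]furan
Conditions: CH2=CHMgBr (1.5 equiv), CuI (10 mol %), THF, −30 to 0 °C
Reagents that add atoms: none
Why: copper-catalysed cross-coupling of a Grignard reagent with a primary allylic bromide, in which attack at the unhindered CH2Br carbon rather than the γ-carbon should keep the E-trisubstituted alkene and place the vinyl group one carbon from it.

Step 10
Reactants: 8 (2S)-1-(furan-3-yl)pent-3-yn-2-yl acetate; 17 3-[(3E)-4-methylhepta-3,6-dien-1-yl]furan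
Product: 19 (2S,3E,6E,8E)-1,11-di(furan-3-yl)-4,8-dimethylundeca-3,6,8-trien-2-yl acetate, via ruthenacyclopentene 18 (not isolated)
Conditions: [CpRu(MeCN)3]PF6 (10 mol %), 17 (1.5 equiv), degassed acetone, rt; chromatography on Et3N-buffered silica
Reagents that add atoms: none
Why: The cationic CpRu fragment (divalent ruthenium) binds the alkyne of 8 and the monosubstituted alkene of 17 and couples them oxidatively to ruthenacyclopentene 18 (tetravalent ruthenium) with C4–C5 in place and ruthenium on C3 and C6; β-hydride elimination of a doubly allylic hydrogen on the exocyclic C7 and C–H reductive elimination at C3 then release 19 and the catalyst. The closest known reaction type is the ruthenium-catalysed Alder-ene type coupling of monosubstituted alkenes with methyl-capped, propargylically branched alkynes to 1,4-dienes. No ring of the target closes (the only ring is the transient five-membered metallacycle) and no stereocentre is created, since the C2–O bond is untouched and the (S) configuration is carried through. Carbon and hydrogen are delivered syn across the alkyne, which puts the C3 hydrogen cis to C5 and so gives 3E, and the β-hydride elimination should give the trans C6=C7 bond in conjugation with the 8E alkene already present. The step needs bond formation at C4 and not C3, which the branched acetoxy-bearing C2 should secure by keeping the more hindered C3 on ruthenium, and it needs a single alkene to react, which holds because the trisubstituted C8=C9 cannot enter the metallacycle and C7 carries the only β-hydrogens outside the ring. The neutral medium should spare the acetate, the bis-allylic C5 and both furans, and the excess of 17 is meant to compete with the product diene for the metal.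

**Compound list**

1 | 2-(furan-3-yl)acetic acid | OC(=O)Cc1ccoc1 | starting material
2 | 2-(furan-3-yl)-1-(1H-imidazol-1-yl)ethan-1-one (acyl imidazolide) | O=C(Cc1ccoc1)n1ccnc1 | intermediate (not isolated)
3 | 2-(furan-3-yl)-N-methoxy-N-methylacetamide | CON(C)C(=O)Cc1ccoc1 | intermediate
4 | prop-1-ynylmagnesium bromide | CC#C[Mg]Br | starting material
5 | bromomagnesium 1-(furan-3-yl)-2-[methoxy(methyl)amino]pent-3-yn-2-olate (magnesium hemiaminal chelate) | CC#CC(Cc1ccoc1)(O[Mg]Br)N(C)OC | intermediate (not isolated)
6 | 1-(furan-3-yl)pent-3-yn-2-one | CC#CC(=O)Cc1ccoc1 | intermediate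
7 | (2S)-1-(furan-3-yl)pent-3-yn-2-ol | O[C@H](C#CC)Cc1ccoc1 | intermediate
8 | (2S)-1-(furan-3-yl)pent-3-yn-2-yl acetate | CC(=O)O[C@H](C#CC)Cc1ccoc1 | intermediate
9 | 3-(furan-3-yl)propanoic acid | OC(=O)CCc1ccoc1 | starting material
10 | 3-(furan-3-yl)propan-1-ol | OCCCc1ccoc1 | intermediate
11 | ethyl 2-(triphenylphosphoranylidene)propanoate | CCOC(=O)C(C)=P(c1ccccc1)(c1ccccc1)c1ccccc1 | starting material
12 | 3-(furan-3-yl)propanal | O=CCCc1ccoc1 | intermediate (not isolated)
13 | ethyl (2E)-5-(furan-3-yl)-2-methylpent-2-enoate | CCOC(=O)/C(C)=C/CCc1ccoc1 | intermediate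
14 | (2E)-5-(furan-3-yl)-2-methylpent-2-en-1-ol | OC/C(C)=C/CCc1ccoc1 | intermediate
15 | 3-[(3E)-5-bromo-4-methylpent-3-en-1-yl]furan | BrC/C(C)=C/CCc1ccoc1 | intermediate
16 | vinylmagnesium bromide | C=C[Mg]Br | starting material
17 | 3-[(3E)-4-methylhepta-3,6-dien-1-yl]furan | C=CC/C(C)=C/CCc1ccoc1 | intermediate
18 | cyclopentadienyl ruthenacyclopent-2-ene cation (ring Ru–C3=C4(Me)–C5H2–C6H; C3 bears the (S)-CH(OAc)CH2(3-furyl) group, C6 the (2E)-5-(furan-3-yl)-2-methylpent-2-enyl group) | CC(=O)O[C@@H](Cc1ccoc1)C2=C(C)CC(C/C(C)=C/CCc3ccoc3)[Ru+]2C4C=CC=C4 | intermediate (not isolated)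
19 | (2S,3E,6E,8E)-1,11-di(furan-3-yl)-4,8-dimethylundeca-3,6,8-trien-2-yl acetate | CC(=O)O[C@H](/C=C(\C)C/C=C/C(C)=C/CCc1ccoc1)Cc1ccoc1 | target

**Count and risks**

Total step count: 10. Longest linear sequence: 6 steps (steps 5 to 10, from acid 9); the alkyne branch (steps 1 to 4) joins at step 10.

Steps most likely to fail:

1. Step 10. Turnover may stall because the conjugated diene of the product, or the 1,4-diene of 17 acting as a chelate, ties up the cationic ruthenium. Bond formation may also stray to C3, and slow ionisation of the allylic acetate of the product by the same cation would erode C2. Fallback, setting out from 14 and 7 and coming back at 19: the C4–C5 bond is made by syn-hydrozirconation of the alkyne and a palladium-catalysed alkenyl–allyl coupling, with the acetate installed last. Alcohol 14 is oxidised with MnO2 (CH2Cl2, rt) to (2E)-5-(furan-3-yl)-2-methylpent-2-enal F1. Addition of vinylmagnesium bromide 16 (THF, −78 °C) gives racemic (4E)-7-(furan-3-yl)-4-methylhepta-1,4-dien-3-ol F2, and PBr3 (Et2O, −10 °C) should convert it with allylic transposition into the conjugated primary bromide 3-[(3E,5E)-7-bromo-4-methylhepta-3,5-dien-1-yl]furan F3. Alcohol 7 is silylated (TBSCl, imidazole, DMF) to tert-butyl{[(2S)-1-(furan-3-yl)pent-3-yn-2-yl]oxy}dimethylsilane F4. Cp2Zr(H)Cl (THF, rt) should add hydrogen to C3 and zirconium to the less hindered, methyl-bearing C4, giving chlorobis(cyclopentadienyl){(2E,4S)-4-[(tert-butyldimethylsilyl)oxy]-5-(furan-3-yl)pent-2-en-2-yl}zirconium F5. This is not isolated but coupled with F3 under Pd(PPh3)4 (zerovalent palladium, 5 mol %) and catalytic ZnCl2 at the unsubstituted allyl terminus, to give tert-butyl{[(2S,3E,6E,8E)-1,11-di(furan-3-yl)-4,8-dimethylundeca-3,6,8-trien-2-yl]oxy}dimethylsilane F6. Bu4NF (THF) frees (2S,3E,6E,8E)-1,11-di(furan-3-yl)-4,8-dimethylundeca-3,6,8-trien-2-ol F7, and Ac2O, pyridine and DMAP as in step 4 return to 19.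

2. Step 9. The vinylcopper species may attack the γ-carbon (SN2' pathway) and give the branched diene, or the allylic bromide may homocouple. Fallback, setting out from 15 and coming back at 17: the copper manifold is replaced by a Stille coupling with tributyl(vinyl)stannane (Pd2(dba)3, tri(2-furyl)phosphine, THF, 50 °C). Here zerovalent palladium forms a π-allyl complex that should be vinylated at its less substituted terminus with the E geometry kept.

3. Step 3. Facial discrimination between the propynyl and furylmethyl groups may be insufficient, or the α-acidic ynone may isomerise or condense on the basic amido-ruthenium catalyst before hydride delivery. Fallback, setting out from 6 and coming back at 7: catalytic hydrogen transfer is given up for a stoichiometric chiral organoborane, the Midland reduction with (S)-Alpine-Borane (B-isopinocampheyl-9-borabicyclo[3.3.1]nonane from (−)-α-pinene, THF, rt). This metal- and base-free cyclic hydride transfer treats the alkynyl group as the small substituent and should give the (S)-carbinol.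

Further compounds
F1 | step 10 | (2E)-5-(furan-3-yl)-2-methylpent-2-enal | O=C/C(C)=C/CCc1ccoc1
F2 | step 10 | (4E)-7-(furan-3-yl)-4-methylhepta-1,4-dien-3-ol (racemic) | C=CC(O)/C(C)=C/CCc1ccoc1
F3 | step 10 | 3-[(3E,5E)-7-bromo-4-methylhepta-3,5-dien-1-yl]furan | BrC/C=C/C(C)=C/CCc1ccoc1
F4 | step 10 | tert-butyl{[(2S)-1-(furan-3-yl)pent-3-yn-2-yl]oxy}dimethylsilane | CC(C)(C)[Si](C)(C)O[C@H](C#CC)Cc1ccoc1
F5 | step 10 | chlorobis(cyclopentadienyl){(2E,4S)-4-[(tert-butyldimethylsilyl)oxy]-5-(furan-3-yl)pent-2-en-2-yl}zirconium | C/C(=C\[C@@H](O[Si](C)(C)C(C)(C)C)Cc1ccoc1)[Zr](Cl)(C2C=CC=C2)C3C=CC=C3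
F6 | step 10 | tert-butyl{[(2S,3E,6E,8E)-1,11-di(furan-3-yl)-4,8-dimethylundeca-3,6,8-trien-2-yl]oxy}dimethylsilane | CC(C)(C)[Si](C)(C)O[C@H](/C=C(\C)C/C=C/C(C)=C/CCc1ccoc1)Cc1ccoc1
F7 | step 10 | (2S,3E,6E,8E)-1,11-di(furan-3-yl)-4,8-dimethylundeca-3,6,8-trien-2-ol | O[C@H](/C=C(\C)C/C=C/C(C)=C/CCc1ccoc1)Cc1ccoc1
F0 | step 9 | none | none
F0 | step 3 | none | none
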